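Thursday's run, at half Saturday's substrate charge, shows you how the two mirror images part. By 60.0 min the left-handed substrate stands at 23% of the two charged together and the right-handed at 44%, each having started as half of that total.

all flasks: precatalyst 1.4 mol%; stray impurity 0.17 mM
- Saturday's: left-handed substrate 38 mM; right-handed substrate 38 mM; partner 3 equiv; protic impurity 0.76 mM; the very flask that is asked about, followed so far
- Thursday's: left-handed substrate 19 mM; right-handed substrate 19 mM; partner 3 equiv; protic impurity 0.76 mM; run made earlier
- flask: left-handed substrate 38 mM; right-handed substrate 38 mM; partner 3.00 equiv; protic impurity 0.760 mM; time 1.0 h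

| run | time / min | right-handed substrate / % | left-handed substrate / % |
|---|---|---|---|
| Saturday's | 1.00 | 47 | 50 |
| Saturday's | 2.50 | 49 | 48 |
| Saturday's | 5.00 | 48 | 45 |
| Saturday's | 8.00 | 47 | 36 |
| Saturday's | 10.0 | 49 | 30 |
| Thursday's | 5.00 | 51 | 49 |
| Thursday's | 15.0 | 50 | 45 |
| Thursday's | 30.0 | 48 | 34 |
| Thursday's | 40.0 | 45 | 34 |
| Thursday's | 60.0 | 44 | 23 |

(each reading ± 2 percentage points)

- free catalyst is single-handed; left-handed substrate and right-handed substrate are mirror images of each other, charged as a racemate, each of them at the stated concentration

* whether the excess of right-handed substrate over left-handed substrate among what is left of the two reaches 80% by 1.0 h (no / yes)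
* the highest excess of right-handed substrate over left-handed substrate among what is left of the two up to 1.0 h

Count in e-folds: the natural log of a substrate's charge over what is left of it. Thursday's left-handed e-folds over right-handed e-folds give a selectivity factor of 6.07. That is a loose reading, since the right-handed loss is 6 percentage points against a scatter of 2 points.

An excess of 80% means [right-handed substrate] is 9.00 times [left-handed substrate]. Suppose the right-handed substrate did not react at all: 2.20 left-handed e-folds would reach that ratio. Suppose instead that both reacted alike: the ratio stays where it started. Thursday's run lies between, so you need more than the first count, and my figure is 2.63, the left-handed e-folds needed.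

Saturday's left-handed readings, after a slow start, fall at about 0.0811 min⁻¹ between 5.00 min and 10.0 min. Held steady, that reaches the count near 36.1 min, and by 1.0 h it gives me 4.57 e-folds, an excess of 95.7%.

The forecast says yes and puts the top lower than my figure, at 93%, within 80% to 99%, allowing for slow catalyst decay; it adds that “the maximum falls at the end of the window”.

The flask answers yes, passing 80% at 0.641 h and topping out at 95.0%.

    partner + precatalyst → free catalyst + spent reagent (k = 0.0500 M⁻¹ s⁻¹)
    free catalyst + stray impurity → spent catalyst (k = 5200 M⁻¹ s⁻¹)
    partner + protic impurity → quenched reagent (k = 2.40 M⁻¹ s⁻¹)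
    partner + catalyst intermediate A → free catalyst + left-handed product (k = 3.50 M⁻¹ s⁻¹)
    free catalyst + left-handed substrate ⇌ catalyst intermediate A (K = 36.0 M⁻¹, k = 1100 M⁻¹ s⁻¹)
    partner + catalyst intermediate B → free catalyst + right-handed product (k = 0.700 M⁻¹ s⁻¹)
    free catalyst + right-handed substrate ⇌ catalyst intermediate B (K = 40.0 M⁻¹, k = 150 M⁻¹ s⁻¹)

By 1.0 h this flask holds 0.91% of its left-handed charge, which is 4.70 e-folds, more than the 2.63 I reckoned, while 35% of its right-handed charge remains. With twice the precatalyst and all other amounts as they are, the excess at the end is >99.9%, which on this count stands for at least 9.10 e-folds, twice this flask's 4.70.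

The readings were generated by integration with constants of no real substance, noise included.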